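**Retrosynthetic overview**
1. Naamidine E ⇒ naamine E + 1-methylparabanic acid. This silyl-mediated dehydrative C–N coupling is the last step, and the dehydrohydantoin ring is bought.
2. Key cut: imidazole C5–CH2Ar ⇒ a C5-unsubstituted 2-aminoimidazole used as a neutral ene-guanidine π-nucleophile + an o-quinone methide of the hydroquinone ring. This avoids imidazole metalation and α-aminoketone/cyanamide condensation.
3. o-Quinone methide ⇒ phenolic Mannich base of mono-O-benzyl-2,3-dimethoxyhydroquinone ⇒ C2v-symmetric 2,3-dimethoxy-1,4-benzoquinone.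
4. 2-Aminoimidazole ⇒ cyanamide + N-methyl-3-arylpropargylamine (guanylation / 5-exo-dig hydroamination / aromatisation) ⇒ Sonogashira coupling of 4-iodoanisole with N-methylpropargylamine.
5. Ring order: the imidazole is the only ring built (step 2). Both arenes and the hydantoin arrive preformed.

**Assumption:** the target SMILES has no stereocentre and no stereogenic double bond. The compound is achiral, so no stereocontrol is needed, and it is made as the drawn 2-NH tautomer.

**Step 1**
Reactants: 1 4-iodoanisole; 2 N-methylprop-2-yn-1-amine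
Product: 3 3-(4-methoxyphenyl)-N-methylprop-2-yn-1-amine
Conditions: PdCl2(PPh3)2 (2 mol %), CuI (4 mol %), Et3N, rt → 40 °C, Ar
Reagents that add atoms: none
Why: Sonogashira coupling, in which the aryl iodide adds oxidatively to Pd(0) at rt and the copper acetylide transmetalates, while the free secondary amine is a spectator under these base-mild conditions.

**Step 2**
Reactants: 3 3-(4-methoxyphenyl)-N-methylprop-2-yn-1-amine
Product: 6 4-(4-methoxybenzyl)-1-methyl-1H-imidazol-2-amine, via 1-[3-(4-methoxyphenyl)prop-2-yn-1-yl]-1-methylguanidine 4 (not isolated), via (4Z)-4-(4-methoxybenzylidene)-1-methylimidazolidin-2-imine 5 (not isolated)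
Conditions: H2NCN (3 equiv, in portions), La(OTf)3 (10 mol %), 1,4-dioxane, 100 °C, sealed tube, Ar
Reagents that add atoms: cyanamide, N#CN
Why: Lanthanide-catalysed guanylation of the secondary amine with cyanamide gives 4, whose NH2 closes by 5-exo-dig intramolecular hydroamination of the aryl alkyne to 5, and a 1,3-prototropic shift aromatises it, so N-methyl sits by construction next to the unsubstituted C5.

**Step 3**
Reactants: 7 2,3-dimethoxy-1,4-benzoquinone
Product: 8 2,3-dimethoxybenzene-1,4-diol
Conditions: Na2S2O4, EtOAc/H2O, rt, 15 min, Ar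
Reagents that add atoms: none
Why: Dithionite two-electron reduction of a quinone to its hydroquinone is fast and leaves the methyl ethers untouched.

**Step 4**
Reactants: 8 2,3-dimethoxybenzene-1,4-diol
Product: 9 4-(benzyloxy)-2,3-dimethoxyphenol
Conditions: BnBr (1.0 equiv), K2CO3 (1.0 equiv), 8 (2 equiv, excess recovered), degassed DMF, rt, Ar
Reagents that add atoms: benzyl bromide, BrCc1ccccc1
Why: Williamson etherification, where the C2v symmetry of 8 makes both OH groups equivalent so only mono- versus di-alkylation must be controlled (excess diol), and the benzyl group later stops the o-quinone methide from tautomerising to a methylquinone.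

**Step 5**
Reactants: 9 4-(benzyloxy)-2,3-dimethoxyphenol
Product: 10 4-(benzyloxy)-6-[(dimethylamino)methyl]-2,3-dimethoxyphenol
Conditions: 37 % aq CH2O, 40 % aq Me2NH, EtOH, rt → 60 °C
Reagents that add atoms: formaldehyde, C=O; dimethylamine, CNC
Why: Phenol Mannich reaction, in which C6 is the only position ortho to the free OH (para is blocked) and is also para to the 3-OMe group, so a single regioisomer forms.

**Step 6 (key step)**
Reactants: 6 4-(4-methoxybenzyl)-1-methyl-1H-imidazol-2-amine; 10 4-(benzyloxy)-6-[(dimethylamino)methyl]-2,3-dimethoxyphenol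
Product: 12 2-{[2-amino-4-(4-methoxybenzyl)-1-methyl-1H-imidazol-5-yl]methyl}-4-(benzyloxy)-5,6-dimethoxyphenol, via 4-(benzyloxy)-2,3-dimethoxy-6-methylidenecyclohexa-2,4-dien-1-one 11 (not isolated)
Conditions: 6 (1.3 equiv), 10 added over 4 h, degassed DMF, 120 °C, Ar sparge (−Me2NH)
Reagents that add atoms: none
Why: Proposed new method: heating the Mannich base expels volatile Me2NH (retro-Michael) to give the electron-rich o-quinone methide 11 at low stationary concentration, and C5 of 6, the only free ring carbon and the β-carbon of the cyclic ene-guanidine (its σ-complex is an amidinium ion), adds to the exocyclic CH2 in a Michael/Friedel–Crafts sense with rearomatisation of both phenol and imidazole making the C–C bond irreversible, whereas N3- or N2-adducts and any [4+2] O,N-ketal adduct are themselves o-hydroxybenzyl-amine type precursors that revert at 120 °C and funnel to 12; the closest known reaction types are thermal o-quinone methide C-alkylation of indoles, 6-aminouracils, aminopyrazoles and enaminones by phenolic Mannich bases, and C4(5)-hydroxyalkylation of 2-aminoimidazoles by aldehydes.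

**Step 7**
Reactants: 12 2-{[2-amino-4-(4-methoxybenzyl)-1-methyl-1H-imidazol-5-yl]methyl}-4-(benzyloxy)-5,6-dimethoxyphenol
Product: 13 naamine E, 2-{[2-amino-4-(4-methoxybenzyl)-1-methyl-1H-imidazol-5-yl]methyl}-5,6-dimethoxybenzene-1,4-diol
Conditions: H2 (1 atm), 10 % Pd/C, degassed MeOH, rt; filtered under Ar and used directly
Reagents that add atoms: none
Why: Catalytic hydrogenolysis cleaves only the aryl O-benzyl bond, because the diarylmethane C–C bonds, the methyl ethers and the aminoimidazole are inert at 1 atm.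

**Step 8**
Reactants: 13 naamine E; 14 1-methylimidazolidine-2,4,5-trione (1-methylparabanic acid)
Product: 18 naamidine E, 4-({5-[(2,5-dihydroxy-3,4-dimethoxyphenyl)methyl]-4-[(4-methoxyphenyl)methyl]-1-methyl-1H-imidazol-2-yl}amino)-1-methyl-1H-imidazole-2,5-dione, via 1-methyl-4-[(trimethylsilyl)oxy]-1H-imidazole-2,5-dione 15 (not isolated), via naamine E bis(O-trimethylsilyl) ether 16 (not isolated), via naamidine E bis(O-trimethylsilyl) ether 17 (not isolated)
Conditions: 14, BSA, MeCN, 80 °C; 13, BSA, PhMe, rt; combine, PhMe, 110 °C, Ar; then MeOH, rt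
Reagents that add atoms: none
Why: Silyl-mediated dehydrative condensation (addition–elimination on an O-silyl imidate), in which BSA turns the N3-H/C4=O lactam of 14 into the only carbon carrying a leaving group so the exocyclic NH2 attacks C4 and gives the drawn connectivity, while transient TMS ethers shield the hydroquinone from oxidation and fall off in methanol.

**Compound list**
1 | 4-iodoanisole | COc1ccc(I)cc1 | starting material
2 | N-methylprop-2-yn-1-amine | CNCC#C | starting material
3 | 3-(4-methoxyphenyl)-N-methylprop-2-yn-1-amine | CNCC#Cc1ccc(OC)cc1 | intermediate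
4 | 1-[3-(4-methoxyphenyl)prop-2-yn-1-yl]-1-methylguanidine | CN(CC#Cc1ccc(OC)cc1)C(N)=N | intermediate (not isolated)
5 | (4Z)-4-(4-methoxybenzylidene)-1-methylimidazolidin-2-imine | CN1C/C(=C/c2ccc(OC)cc2)NC1=N | intermediate (not isolated)
6 | 4-(4-methoxybenzyl)-1-methyl-1H-imidazol-2-amine | Cn1cc(Cc2ccc(OC)cc2)nc1N | intermediate
7 | 2,3-dimethoxy-1,4-benzoquinone | COC1=C(OC)C(=O)C=CC1=O | starting material
8 | 2,3-dimethoxybenzene-1,4-diol | COc1c(O)ccc(O)c1OC | intermediate
9 | 4-(benzyloxy)-2,3-dimethoxyphenol | COc1c(O)ccc(OCc2ccccc2)c1OC | intermediate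
10 | 4-(benzyloxy)-6-[(dimethylamino)methyl]-2,3-dimethoxyphenol | COc1c(O)c(CN(C)C)cc(OCc2ccccc2)c1OC | intermediate
11 | 4-(benzyloxy)-2,3-dimethoxy-6-methylidenecyclohexa-2,4-dien-1-one | C=C1C=C(OCc2ccccc2)C(OC)=C(OC)C1=O | intermediate (not isolated)
12 | 2-{[2-amino-4-(4-methoxybenzyl)-1-methyl-1H-imidazol-5-yl]methyl}-4-(benzyloxy)-5,6-dimethoxyphenol | COc1ccc(Cc2nc(N)n(C)c2Cc2cc(OCc3ccccc3)c(OC)c(OC)c2O)cc1 | intermediate
13 | naamine E | COc1ccc(Cc2nc(N)n(C)c2Cc2cc(O)c(OC)c(OC)c2O)cc1 | intermediate
14 | 1-methylimidazolidine-2,4,5-trione | CN1C(=O)NC(=O)C1=O | starting material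
15 | 1-methyl-4-[(trimethylsilyl)oxy]-1H-imidazole-2,5-dione | CN1C(=O)N=C(O[Si](C)(C)C)C1=O | intermediate (not isolated)
16 | naamine E bis(O-trimethylsilyl) ether | COc1ccc(Cc2nc(N)n(C)c2Cc2cc(O[Si](C)(C)C)c(OC)c(OC)c2O[Si](C)(C)C)cc1 | intermediate (not isolated)
17 | naamidine E bis(O-trimethylsilyl) ether | COc1ccc(Cc2nc(NC3=NC(=O)N(C)C3=O)n(C)c2Cc2cc(O[Si](C)(C)C)c(OC)c(OC)c2O[Si](C)(C)C)cc1 | intermediate (not isolated)
18 | naamidine E | COc1ccc(Cc2nc(NC3=NC(=O)N(C)C3=O)n(C)c2Cc2cc(O)c(OC)c(OC)c2O)cc1 | target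

**Total step count:** 8. **Longest linear sequence:** 6 steps (7 → 8 → 9 → 10 → 12 → 13 → 18).

**Three steps most likely to fail**

**Step 6.** The risks are N- versus C-alkylation of the ambident aminoimidazole and dimerisation of 11. The fallback replaces the neutral π-nucleophile with a site-defined C5 carbanion and the quinone methide with an aldehyde. It sets out from 9 and 6 and comes back at 12. Phenol 9 is ortho-formylated (MgCl2, Et3N, paraformaldehyde, MeCN, reflux; Casnati–Skattebøl) to 5-(benzyloxy)-2-hydroxy-3,4-dimethoxybenzaldehyde F1. Amine 6 is masked with DMF dimethyl acetal (PhMe, 80 °C) as N'-[4-(4-methoxybenzyl)-1-methyl-1H-imidazol-2-yl]-N,N-dimethylformimidamide F2. n-BuLi (THF, −78 °C) deprotonates F2 at its only ring C–H to give {2-[(E)-(dimethylaminomethylidene)amino]-4-(4-methoxybenzyl)-1-methyl-1H-imidazol-5-yl}lithium F3. About 2.1 equiv of F3 are used, since the first equivalent only deprotonates the phenol of F1 and is recovered as F2. Addition to the aldehyde gives racemic N'-[5-{[5-(benzyloxy)-2-hydroxy-3,4-dimethoxyphenyl](hydroxy)methyl}-4-(4-methoxybenzyl)-1-methyl-1H-imidazol-2-yl]-N,N-dimethylformimidamide F4. Ionic deoxygenation (Et3SiH, TFA, CH2Cl2, 0 °C) removes this temporary stereocentre and gives N'-[5-[5-(benzyloxy)-2-hydroxy-3,4-dimethoxybenzyl]-4-(4-methoxybenzyl)-1-methyl-1H-imidazol-2-yl]-N,N-dimethylformimidamide F5. Acid hydrolysis of the formamidine (2 M HCl, MeOH, 60 °C) returns 12.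

**Step 2.** The risks are sluggish guanylation, cyanamide dimerisation and incomplete cyclisation. The fallback separates the events and uses a protected guanidine with π-acid catalysis. It sets out from 3 and comes back at 6. Amine 3 is guanylated with N,N'-di-Boc-N''-triflylguanidine (Et3N, CH2Cl2, rt) to N,N'-di-Boc-N''-methyl-N''-[3-(4-methoxyphenyl)prop-2-yn-1-yl]guanidine F6. AgOAc (10 mol %, AcOH/CH2Cl2, rt) then effects 5-exo-dig anti-aminometalation to tert-butyl (5Z)-2-[(tert-butoxycarbonyl)imino]-5-(4-methoxybenzylidene)-3-methylimidazolidine-1-carboxylate F7. TFA/CH2Cl2 removes both Boc groups with spontaneous aromatisation to 6.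

**Step 8.** The risks are oxidation of the hydroquinone at 110 °C and a low-yielding condensation. The fallback reverses the order, so the dehydrohydantoin is attached while the ring is still a mono-benzyl ether and the hydroquinone is released last without hydrogen. It sets out from 12 (with 14, activated as 15) and comes back at 18. BSA converts 12 into the O-trimethylsilyl ether of 12 F8, which condenses with 15 (PhMe, 110 °C) to the O-trimethylsilyl ether of 5'-O-benzylnaamidine E F9. Methanol releases 5'-O-benzylnaamidine E F10. BCl3 with pentamethylbenzene as cation scavenger (CH2Cl2, −78 °C) cleaves the aryl benzyl ether without touching the C=N bond and gives 18.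

**Further compounds**
F1 | step 6 | 5-(benzyloxy)-2-hydroxy-3,4-dimethoxybenzaldehyde | COc1c(O)c(C=O)cc(OCc2ccccc2)c1OC
F2 | step 6 | N'-[4-(4-methoxybenzyl)-1-methyl-1H-imidazol-2-yl]-N,N-dimethylformimidamide | CN(C)/C=N/c1nc(Cc2ccc(OC)cc2)cn1C
F3 | step 6 | {2-[(E)-(dimethylaminomethylidene)amino]-4-(4-methoxybenzyl)-1-methyl-1H-imidazol-5-yl}lithium | CN(C)/C=N/c1nc(Cc2ccc(OC)cc2)c([Li])n1C
F4 | step 6 | racemic N'-[5-{[5-(benzyloxy)-2-hydroxy-3,4-dimethoxyphenyl](hydroxy)methyl}-4-(4-methoxybenzyl)-1-methyl-1H-imidazol-2-yl]-N,N-dimethylformimidamide | CN(C)/C=N/c1nc(Cc2ccc(OC)cc2)c(C(O)c2cc(OCc3ccccc3)c(OC)c(OC)c2O)n1C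
F5 | step 6 | N'-[5-[5-(benzyloxy)-2-hydroxy-3,4-dimethoxybenzyl]-4-(4-methoxybenzyl)-1-methyl-1H-imidazol-2-yl]-N,N-dimethylformimidamide | CN(C)/C=N/c1nc(Cc2ccc(OC)cc2)c(Cc2cc(OCc3ccccc3)c(OC)c(OC)c2O)n1C
F6 | step 2 | N,N'-di-Boc-N''-methyl-N''-[3-(4-methoxyphenyl)prop-2-yn-1-yl]guanidine | CN(CC#Cc1ccc(OC)cc1)C(=NC(=O)OC(C)(C)C)NC(=O)OC(C)(C)C
F7 | step 2 | tert-butyl (5Z)-2-[(tert-butoxycarbonyl)imino]-5-(4-methoxybenzylidene)-3-methylimidazolidine-1-carboxylate | CN1C/C(=C/c2ccc(OC)cc2)N(C(=O)OC(C)(C)C)C1=NC(=O)OC(C)(C)C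
F8 | step 8 | O-trimethylsilyl ether of 12 | COc1ccc(Cc2nc(N)n(C)c2Cc2cc(OCc3ccccc3)c(OC)c(OC)c2O[Si](C)(C)C)cc1
F9 | step 8 | O-trimethylsilyl ether of 5'-O-benzylnaamidine E | COc1ccc(Cc2nc(NC3=NC(=O)N(C)C3=O)n(C)c2Cc2cc(OCc3ccccc3)c(OC)c(OC)c2O[Si](C)(C)C)cc1
F10 | step 8 | 5'-O-benzylnaamidine E | COc1ccc(Cc2nc(NC3=NC(=O)N(C)C3=O)n(C)c2Cc2cc(OCc3ccccc3)c(OC)c(OC)c2O)cc1
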